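**Retrosynthetic overview**

1. The strategy rests on the 5,5-dimethylfuran-2(5H)-one ring on flavone C8 (O1', C2' the carbonyl, C3' bonded to C8, C4' the CH, C5' the CMe2): it is read as an aryl alkyne (C3'≡C4'), a tertiary carbinol carbon (C5' with its oxygen) and one molecule of CO (C2').
2. Last disconnection: the butenolide goes back to 8-(3-hydroxy-3-methylbut-1-ynyl)-7-methoxyflavone and CO by palladium cyclocarbonylation, which forms C3'–C2' and O1'–C5'.
3. The C8–C(sp) bond goes back to 8-iodo-7-methoxyflavone and 2-methylbut-3-yn-2-ol (Sonogashira coupling); coupling after the pyranone is closed avoids an ortho-iodophenol that would cyclize to a benzofuran.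
4. The pyranone ring C goes back through a 1,3-diketone to 2-hydroxy-3-iodo-4-methoxyacetophenone and benzoyl chloride; the acetophenone comes from 2,4-dihydroxyacetophenone by C3 iodination and 4-O-methylation.
5. Ring order: ring A and the phenyl ring B are bought, ring C is closed in step 4, the butenolide is closed last in step 6.

Key step: step 6

Remark: lithium and potassium salts, enolates and catalyst-bound organopalladium species that are only passing forms of a numbered compound are described in words and carry no number.

**Step 1**
Reactants: 1 2,4-dihydroxyacetophenone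
Product: 2 2,4-dihydroxy-3-iodoacetophenone
Conditions: I2 (0.4 equiv), HIO3 (0.2 equiv), EtOH–H2O, 35–40 °C
Reagents that add atoms: iodine, II; iodic acid, OI(=O)=O
Why: Electrophilic aromatic iodination with the iodine/iodic acid couple, which delivers every iodine atom to the arene; the position between the two hydroxyls (C3) is the one expected under these conditions, as in the conversion of resorcinol into 2-iodoresorcinol, and the exact 1:1 iodine stoichiometry should hold back the 3,5-diiodide.

**Step 2**
Reactants: 2 2,4-dihydroxy-3-iodoacetophenone
Product: 3 2-hydroxy-3-iodo-4-methoxyacetophenone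
Conditions: MeI (1.05 equiv), K2CO3 (1.1 equiv), acetone, reflux
Reagents that add atoms: iodomethane, CI
Why: Williamson ether synthesis that should be selective for the 4-hydroxyl, because the 2-hydroxyl is held in a hydrogen bond to the acetyl carbonyl and is the less acidic and less nucleophilic of the two.

**Step 3**
Reactants: 3 2-hydroxy-3-iodo-4-methoxyacetophenone; 4 benzoyl chloride
Product: 5 1-(2-hydroxy-3-iodo-4-methoxyphenyl)-3-phenylpropane-1,3-dione
Conditions: LiN(SiMe3)2 (3.1 equiv), THF, −78 to −10 °C; then 4 (1.0 equiv), −78 °C to rt; aq. HCl
Reagents that add atoms: none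
Why: Direct C-benzoylation of the lithium phenoxide–enolate dianion (Claisen-type acylation that reaches the Baker–Venkataraman diketone in one operation); the enolate carbon is far more nucleophilic than the crowded, iodine-flanked phenoxide, and the third equivalent of base stores the product as its diketonate so that it is not acylated twice.

**Step 4**
Reactants: 5 1-(2-hydroxy-3-iodo-4-methoxyphenyl)-3-phenylpropane-1,3-dione
Product: 6 8-iodo-7-methoxyflavone (8-iodo-7-methoxy-2-phenyl-4H-chromen-4-one)
Conditions: H2SO4 (cat.), AcOH, 90 °C
Reagents that add atoms: none
Why: Acid-catalysed cyclodehydration that completes the Baker–Venkataraman flavone synthesis: the phenol oxygen adds to the benzoyl carbonyl (6-exo-trig) and loss of water gives the aromatic 4-pyranone ring C.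

**Step 5**
Reactants: 6 8-iodo-7-methoxyflavone; 7 2-methylbut-3-yn-2-ol
Product: 8 8-(3-hydroxy-3-methylbut-1-ynyl)-7-methoxyflavone
Conditions: PdCl2(PPh3)2 (5 mol %), CuI (10 mol %), Et3N, DMF, 60 °C
Reagents that add atoms: none
Why: Sonogashira coupling of an aryl iodide with a terminal alkyne; the former phenol oxygen is already part of the pyranone, so no benzofuran can form, and the free tertiary alcohol is tolerated.

**Step 6**
Reactants: 8 8-(3-hydroxy-3-methylbut-1-ynyl)-7-methoxyflavone; 9 carbon monoxide
Product: 11 8-(5,5-dimethyl-2-oxo-2,5-dihydrofuran-3-yl)-7-methoxyflavone, via allenoic acid 10 (not isolated)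
Conditions: Pd(dba)2 (5 mol %), 1,4-bis(diphenylphosphino)butane (5 mol %), CO (40 atm), H2 (10 atm), CH2Cl2, 95 °C, autoclave
Reagents that add atoms: none
Why: Zerovalent palladium carrying the diphosphine, helped by the palladium hydride that H2 generates and that acts as the acid activating the hydroxyl, should ionize the tertiary C5'–OH bond in SN2' sense to a σ-allenylpalladium hydroxide with the metal on C3', the carbon that bears the flavone. CO then inserts into the C3'–Pd bond (new bond C3'–C2') and the acylpalladium hydroxide collapses to allenoic acid 10 with return of zerovalent palladium. The carboxyl oxygen adds to the CMe2 terminus of the allene (new bond O1'–C5') in a 5-endo-trig closure assisted by the palladium hydride or by the acid itself, and protonation at C4' leaves the conjugated butenolide, the only ring closed; no stereocenter is formed. The closest known reaction type is the palladium-catalysed cyclocarbonylation of terminal and internal tertiary propargylic alcohols to 2(5H)-furanones under CO/H2, with the carbonylation of propargylic carbonates to 2,3-dienoates as its mechanistic relative. The regiochemistry needed (CO on the aryl-bearing carbon, oxygen on CMe2) is secured by the position of the hydroxyl, since SN2' ionization can place palladium only on the distal alkyne carbon, and the gem-dimethyl group makes both the ionization and the oxygen attack at C5' easy. Chemoselectivity over hydrogenation of the alkyne or of the flavone C2=C3 bond and over dehydration to the enyne should be secured by a CO pressure several times that of H2.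

**Compound list**

1 | 2,4-dihydroxyacetophenone | CC(=O)c1ccc(O)cc1O | starting material
2 | 2,4-dihydroxy-3-iodoacetophenone | CC(=O)c1ccc(O)c(I)c1O | intermediate
3 | 2-hydroxy-3-iodo-4-methoxyacetophenone | CC(=O)c1ccc(OC)c(I)c1O | intermediate
4 | benzoyl chloride | O=C(Cl)c1ccccc1 | starting material
5 | 1-(2-hydroxy-3-iodo-4-methoxyphenyl)-3-phenylpropane-1,3-dione | COc1ccc(C(=O)CC(=O)c2ccccc2)c(O)c1I | intermediate
6 | 8-iodo-7-methoxyflavone | COc1ccc2c(=O)cc(-c3ccccc3)oc2c1I | intermediate
7 | 2-methylbut-3-yn-2-ol | C#CC(C)(C)O | starting material
8 | 8-(3-hydroxy-3-methylbut-1-ynyl)-7-methoxyflavone | COc1ccc2c(=O)cc(-c3ccccc3)oc2c1C#CC(C)(C)O | intermediate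
9 | carbon monoxide | [C-]#[O+] | starting material
10 | 2-(7-methoxy-4-oxo-2-phenyl-4H-chromen-8-yl)-4-methylpenta-2,3-dienoic acid (not isolated) | COc1ccc2c(=O)cc(-c3ccccc3)oc2c1C(=C=C(C)C)C(=O)O | intermediate
11 | 8-(5,5-dimethyl-2-oxo-2,5-dihydrofuran-3-yl)-7-methoxyflavone | COc1ccc2c(=O)cc(-c3ccccc3)oc2c1C1=CC(C)(C)OC1=O | target

**Step count**

Total steps: 6. Longest linear sequence: 6 steps (from compound 1).

**Steps most likely to fail**

Step 6 (key step). Ionization of the free carbinol at the crowded C8 position may be too slow, so that dehydration to the enyne or hydrogenation of the triple bond or of the flavone C2=C3 bond overtakes carbonylation. The fallback activates the alcohol and carbonylates without hydrogen, in separate operations. It sets out from compound 8, which is converted (LiN(SiMe3)2, methyl chloroformate, THF, −78 °C) into the propargylic methyl carbonate F1. Decarboxylative methoxycarbonylation (Pd(OAc)2, PPh3, CO 10 atm, MeOH, 50 °C; zerovalent palladium formed in the flask) should give the methyl allenoate F2. Saponification (LiOH, THF–H2O, 0 °C) gives allenoic acid 10, where the fallback comes back to the route. Cycloisomerization of 10 with catalytic AgNO3 in acetone at room temperature should then give compound 11.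

Step 1. Iodination at C5 or twofold iodination may compete with substitution at C3 and give isomers that are hard to separate. The fallback postpones the iodination until the pyranone is in place, where bond fixation in a 7-hydroxychromone directs electrophiles to C8. It sets out from compound 1, which is C-benzoylated with compound 4 (LiN(SiMe3)2, 4 equiv, THF, −78 °C to rt) to the diketone F3. Cyclodehydration (H2SO4 cat., AcOH, 90 °C) gives 7-hydroxyflavone F4, which is also commercially available. Iodination (I2, HIO3, aqueous EtOH) should give 7-hydroxy-8-iodoflavone F5, and methylation (MeI, K2CO3, acetone) comes back to the route at compound 6.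

Step 3. O-Benzoylation of the phenoxide, twofold acylation or incomplete enolate formation may erode the C-acylation. The fallback builds the C3 unit by an aldol condensation and closes ring C oxidatively. It sets out from compound 3, which is condensed with benzaldehyde (KOH, EtOH, rt; Claisen–Schmidt condensation) to the 2'-hydroxychalcone F6. Oxidative cyclization (I2 cat., dimethyl sulfoxide, 130 °C) comes back to the route at compound 6.

**Further compounds**

F1 | step 6 | methyl 4-(7-methoxy-4-oxo-2-phenyl-4H-chromen-8-yl)-2-methylbut-3-yn-2-yl carbonate | COC(=O)OC(C)(C)C#Cc1c(OC)ccc2c(=O)cc(-c3ccccc3)oc12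
F2 | step 6 | methyl 2-(7-methoxy-4-oxo-2-phenyl-4H-chromen-8-yl)-4-methylpenta-2,3-dienoate | COC(=O)C(=C=C(C)C)c1c(OC)ccc2c(=O)cc(-c3ccccc3)oc12
F3 | step 1 | 1-(2,4-dihydroxyphenyl)-3-phenylpropane-1,3-dione | O=C(CC(=O)c1ccccc1)c1ccc(O)cc1O
F4 | step 1 | 7-hydroxyflavone | O=c1cc(-c2ccccc2)oc2cc(O)ccc12
F5 | step 1 | 7-hydroxy-8-iodoflavone | O=c1cc(-c2ccccc2)oc2c(I)c(O)ccc12
F6 | step 3 | (E)-1-(2-hydroxy-3-iodo-4-methoxyphenyl)-3-phenylprop-2-en-1-one | COc1ccc(C(=O)/C=C/c2ccccc2)c(O)c1I
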